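- Per minute, substrate and target run on different clocks, and I look for the crossing between them.

substrate 0.10 M; gas phase 3.4 mM (held); time 30 min
- the target standing at 30 min, as a percentage of the substrate charged
- the change that raises the amount of target at 30 min, in percent of the substrate charged most ("none" if none brings more than 2 percentage points) (Friday's / Sunday's / none)
- amount of target at 30 min, in percent of the substrate charged, after Sunday's
- Friday's: doubling the saturation concentration of gas phase, all else as stated
- Sunday's: doubling the transfer coefficient of step 1, all else as stated
- percentages count the substrate that a species holds: one side product B counts as two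
- at the start none of the gas is dissolved
- run time (flask): 30 min

- The transfer coefficient matters little: 0.97 s⁻¹ exceeds the demand k2·[substrate] of 0.140 s⁻¹, so [dissolved gas] stays near saturation.
- Saturation matters through the product 0.286 min⁻¹, the pseudo-first-order constant of target formation from substrate.
- Step 3 is a small correction: 1.8 × 10⁻⁴ s⁻¹ diverts about 3.78% of the substrate.
- Step 4 matters more than step 3. Substrate is spent while target is still rising, so I take target at about 0.400 of the charge on average over that spending, and each side product B takes two substrate units, so step 4 diverts about 12.4%.
- Step 5 needs the best value: k5·t is 1.39, so a relative error in 7.7 × 10⁻⁴ s⁻¹ reaches the answer magnified by that factor.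
- The crossing time, when making and loss of target balance with side steps ignored, is ln(ka/k5)/(ka−k5) = 7.61 min. Beyond it, target falls on the k5 clock.
- My reckoning is a selectivity of 83.8%, times a head-start factor ka/(ka−k5) of 1.19, times exp(−k5·t). That gives 25.0% for the flask and for Sunday's, whose k1 is not in it.
- Friday's doubled ka, with the same average target, gives 25.0%, a gain of 0.0068 percentage points, less than the margin, so I choose none.
- The forecast gives 24.9% (23.5% to 26.3%), none, and 25.2% after Sunday's (23.8% to 26.6%). On Friday's it says “target forms earlier and decays longer”.
- The flask gives 25.1%, best change none, and 25.0% after Sunday's.

    gas phase ⇌ dissolved gas, rate k1*(csat - [dissolved gas]) (k1 = 0.97 s⁻¹, csat = 3.4 mM)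
    substrate + dissolved gas → target (k2 = 1.4 M⁻¹ s⁻¹)
    substrate → side product A (k3 = 1.8 × 10⁻⁴ s⁻¹)
    substrate + target → side product B (k4 = 0.0074 M⁻¹ s⁻¹)
    target → over-reaction product (k5 = 7.7 × 10⁻⁴ s⁻¹)

- Friday's changes the target by −0.22 points. The flask's 30 min lies past the crossing, with 0.00884% substrate remaining, and so does 80 min. Carrying the flask's target forward on the k5 clock gives 2.49%, and the same flask read at that time holds 2.49%.

The numbers were set for the occasion; no experiment stands behind them.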